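Atom numbering is labdane numbering throughout: ring A = C1–C5 and C10; ring B = C5–C10; C4 carries C18 (methyl) and C19 (ester); C10 carries C20 (formyl); C8 carries C17 (methylene); C9 carries C11–C12, which ends at C13 of the butenolide (C13–C16). Compound numbers are those of the compound list below.

## Analysis of the target

Target 22 is a labdane-type trans-decalin with a methyl ester (C19) and a methyl group (C18) on C4, a formyl group (C20) on C10, an exocyclic methylene (C17) on C8 and a two-carbon chain on C9 that ends at the α-carbon of a butenolide. The four stereocentres C4, C5, C10 and C9 are contiguous, and C4 and C10 are quaternary. The ester and the formyl group are both axial on the β-face (1,3-diaxial), H5 and H9 are axial on the α-face, and C18 and the C9 chain are equatorial. The exocyclic methylene can migrate under acid or metal hydrides, the butenolide is a Michael acceptor with an acidic γ-CH2, and the C20 aldehyde is hindered and has no α-hydrogen. The difficulty lies in the two 1,3-related quaternary centres, the congested C9–C10 bond, and three carbonyl carbons (C12, C19, C20) that must be kept apart. The strategy rests on one feature: C10 is the α-carbon of the C20 aldehyde and C9 is β to C12, so with C12 at the acid oxidation level the C9–C10 bond is the bond of a Michael addition that also closes ring B. Because the aldehyde enolate is planar, the configuration at C10 before ring closure does not matter. The C8 methylene makes the acceptor a 2,4-dienoate whose δ-carbon C17 is also six atoms from C10, so the regiochemistry of this closure has to be argued and cannot be taken for granted.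

## Retrosynthetic reasoning

**C12–C13 (22 ⇒ 19 + 20).** The butenolide is the part most sensitive to base and nucleophiles, so it is attached last and intact. Cutting the sp3–sp2 bond C12–C13 gives a primary alkyl donor at C12 and the commercial bromide 20. Building the lactone ring on the finished decalin would cost several steps. Forward, iodide 19 becomes the zinc reagent 21, which must couple with 20 without touching the C20 aldehyde.

**Oxidation levels at C12 and C20 (19 ⇒ 18 ⇒ 17 ⇒ 16).** The iodide comes from the C12 alcohol, and C12 from the thioester carbon of 16. A C12 hydroxyl and a C20 formyl group in one molecule would close to a six-membered hemiacetal. Both carbonyl groups of 16 are therefore reduced together to diol 17, the unhindered C12 hydroxyl is exchanged for iodide (18), and the neopentyl C20 alcohol is re-oxidised (19). The C19 methyl ester stays untouched because it is axial, neopentyl and far less reactive than a thioester.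

**C9–C10 (16 ⇒ 13), the key disconnection.** Cutting C9–C10 opens ring B and removes both ring B stereocentres, leaving a ring A aldehyde with a dienyl thioester arm that already holds C17. It is cut here because this is the only bond of ring B flanked by a carbonyl α-carbon on one side and a carbonyl β-carbon on the other. The aldehyde 13 may be any mixture of C10 epimers, since both give enolate 14. Forward, 14 must add to C9 and not to C17, from the α-face of C10, with C11 equatorial; the adduct 15 is protonated to 16.

**C9=C11 (13 ⇒ 12 ⇒ 10 + 11).** The unsaturated thioester is made by olefination of enal 10 with phosphonate 11. A molecule with free aldehydes at both C20 and C9 would be a 1,7-dialdehyde prone to aldol condensation and would not distinguish the two in the olefination. C20 is therefore carried as the methyl enol ether (12) and released only in the last step before ring closure.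

**C8=C17 and C8–C9 (10 ⇒ 9 ⇒ 8).** The methylene carbon C17 is added by α-methylenation of the chain aldehyde 9, and C9 by linear hydroformylation of the allyl group of 8. This builds the four-carbon chain C6–C9 from a simple allyl group without any protecting group on the chain.

**C4–C18 (8 ⇒ 6).** The quaternary centre C4 is made late, by methylation of ester enolate 7. The C5 substituent is already present and controls the face: the methyl group enters trans to the chain, which leaves the ester cis to it, as in 22. Introducing the chain next to a finished quaternary C4 would give poor control, because a methyl group and an ester differ little in size.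

**C10=C20 (6 ⇒ 4 + 5).** C20 comes from Wittig reagent 5 and the ring ketone of 4. The enol ether is both the masked aldehyde and, being non-enolisable, the reason the ester can be deprotonated cleanly at C4.

**C4–H and C5–C6 (4 ⇒ 1 + 2).** Conjugate hydride addition to enone ester 1 gives the regiodefined enol silane 3 and sets C4–H enantioselectively. Allylation with 2 then sets C5 trans to the ester. The C4 centre is only a relay: it fixes the absolute configuration of C5 and is re-made in the methylation.

## Alternatives that were turned down

**Alternative 1:** Cut C1–C10 and C9–C11. Ring B is made first as a cyclohexenone (C8 carbonyl, C9=C10), and the two substituents of the C9/C10 pair are added across it: copper-catalysed addition of a vinyl nucleophile to C10, then alkylation of the regenerated C9 enolate with a 2-silyloxyethyl electrophile, giving A1.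
- For: conjugate addition to an enone has no regiochemical ambiguity, and on that point it is more secure than the ring closure chosen here. The C5 substituent should direct both new bonds, and the C8 ketone is a clean handle for the methylene.
- Against: the quaternary centre is made on a β,β-disubstituted enone, and the enolate next to it must then be alkylated by an unactivated primary electrophile with a β-oxygen, which is slow and invites proton transfer and O-alkylation. C20 sits at the alcohol level under a protecting group. Ring A is still missing: C3 must be added, the ring closed and C4 methylated with control, so the hardest relationship (C4/C10, 1,3-diaxial) is postponed. Methylenation, deprotections, two oxidations and the butenolide follow.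
- Comparison: I estimate at least eight steps after A1, against four after 16. The chosen route has ring A and C4 in place and uses the C4 ester as the control element for C10; in exchange it accepts a regiochemical risk that A1 does not have.

**Alternative 2:** Cut C4–C5 and C9–C10 and make both rings from an acyclic β-keto ester triene bearing an 8-phenylmenthyl ester. Manganese- and copper-mediated one-electron oxidation gives a C4 radical that adds to C5; the C10 radical adds to C9; the C8 radical is oxidised to the C8=C17 alkene, giving A2.
- For: two rings, two C–C bonds, four stereocentres and the exocyclic alkene in one operation. On bond-forming economy this is clearly stronger than the chosen route, and chair–chair folding gives the trans-decalin reliably.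
- Against: C10 must carry an oxygenated C20, so the central alkene bears an allylic oxygen that lowers its reactivity toward the electrophilic C4 radical. The terminating oxidation can give endocyclic alkene isomers as well as C8=C17. Facial control comes from a remote auxiliary. The product has a C3 ketone that 22 lacks and must be removed next to quaternary C4 with the methylene present. The hindered axial auxiliary ester must be exchanged for a methyl ester, which realistically means reduction and re-oxidation. C20 deprotection, oxidation and the butenolide remain.
- Comparison: A2 is reached faster, but five to eight corrective steps follow. The chosen route has no C3 oxygen, has the methyl ester from the first compound, sets each stereocentre by a separate element, and gets absolute configuration from a catalyst.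

**Alternative 3:** Cut C10–C20 and C9–C11 by a [2+2] photocycloaddition across the C9=C10 bond of a ring A/ring B enone (C8 carbonyl), with the alkene partner tethered through the C19 carboxylate as a 3-acyloxyacrylate. Irradiation near 350 nm gives cyclobutane lactone A3; retro-aldol cleavage of C20–C11 would then reveal the C20 aldehyde and the C11–C12 ester.
- For: C20 is delivered from the C19 carboxyl through the tether, so the cis relationship of C19 and C20 is guaranteed by connectivity. This is stronger than the substrate-controlled facial selectivity of the chosen route. C20 appears at the aldehyde level, and C9 can equilibrate through the C8 ketone.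
- Against: the bicyclic enone with quaternary C4 and a free acid needs its own synthesis. The enol ester tether must be made from a hindered acid, and an ester link does not easily adopt the folded geometry, so straight versus crossed addition is uncertain. After fragmentation the molecule has a C8 ketone beside a more reactive C20 aldehyde, so methylenation needs protection, and the C12 ester must be told apart from C19.
- Comparison: the chosen route closes ring B with the C8 methylene already present and with C12 as a thioester distinct from C19. It needs no photochemistry and no ketone methylenation beside an aldehyde, at the price of relying on facial selectivity at C10.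

Key step: step 8

Assumption: the (R)-antipode of the bisphosphine in step 1 is taken to give (1R)-3; if the sense of induction is opposite, the (S)-ligand is used. Enone ester 1 is taken as a catalogue compound.

## Route

Step 1
Reactants: 1 methyl 3-oxocyclohex-1-ene-1-carboxylate; 2 3-bromoprop-1-ene (allyl bromide)
Product: 4 methyl (1R,2S)-3-oxo-2-(prop-2-en-1-yl)cyclohexane-1-carboxylate, via silyl enol ether 3 (not isolated)
Conditions: Cu(OAc)2·H2O (cat.), (R)-DTBM-SEGPHOS (cat.), (EtO)2MeSiH, toluene, 0 °C; then 2, Bu4N[Ph3SiF2], THF, 0 °C → rt
Reagents that add atoms: none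
Why: Ligated monovalent copper hydride should deliver hydride to the enone carbon that carries the ester (C4), the ketone being the stronger acceptor (asymmetric conjugate reduction of a β-substituted cyclohexenone), and the silane traps the enolate as the regiodefined enol silane 3. Fluoride then releases the C5 enolate, which is allylated anti to the neighbouring ester to give the trans, diequatorial product, which is also the thermodynamic one.

Step 2
Reactants: 4 methyl (1R,2S)-3-oxo-2-(prop-2-en-1-yl)cyclohexane-1-carboxylate; 5 (methoxymethyl)triphenylphosphonium chloride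
Product: 6 methyl (1R,2S)-3-(methoxymethylidene)-2-(prop-2-en-1-yl)cyclohexane-1-carboxylate (E/Z mixture)
Conditions: 5, KOtBu, THF, 0 °C; then 4, 0 °C → rt
Reagents that add atoms: none
Why: Wittig methoxymethylenation adds C20 as a base-stable enol ether, so the later chain aldehyde never meets a free C20 aldehyde; the ketone reacts far faster than the methyl ester. Any epimerisation at C5 returns the same trans isomer, and the C4–H centre is re-made in step 3.

Step 3
Reactants: 6 methyl (1R,2S)-3-(methoxymethylidene)-2-(prop-2-en-1-yl)cyclohexane-1-carboxylate
Product: 8 methyl (1S,2R)-3-(methoxymethylidene)-1-methyl-2-(prop-2-en-1-yl)cyclohexane-1-carboxylate (E/Z mixture), via lithium ester enolate 7 (not isolated)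
Conditions: LiN(iPr)2, THF, −78 °C; MeI, −78 → −20 °C
Reagents that add atoms: iodomethane, IC
Why: Enolate 7 has exocyclic double bonds on both sides of C5, so allylic 1,3-strain should place the allyl group axial and the electrophile should enter from the opposite face (ester enolate alkylation under 1,2-induction). The methyl group then ends trans to the C5 chain and the ester cis to it, which is the C4 configuration of 22; the C5 descriptor changes from S to R only because the priorities change.

Step 4
Reactants: 8 methyl (1S,2R)-3-(methoxymethylidene)-1-methyl-2-(prop-2-en-1-yl)cyclohexane-1-carboxylate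
Product: 9 methyl (1S,2R)-3-(methoxymethylidene)-1-methyl-2-(4-oxobutyl)cyclohexane-1-carboxylate
Conditions: Rh(acac)(CO)2 (cat.), BiPhePhos (cat.), CO/H2 (1:1, 10 bar), toluene, 60 °C
Reagents that add atoms: carbon monoxide, [C-]#[O+]
Why: Linear-selective hydroformylation with a bulky bisphosphite adds C9 at the terminal alkene carbon; the trisubstituted enol ether should be too hindered to react.

Step 5
Reactants: 9 methyl (1S,2R)-3-(methoxymethylidene)-1-methyl-2-(4-oxobutyl)cyclohexane-1-carboxylate
Product: 10 methyl (1S,2R)-2-(3-formylbut-3-en-1-yl)-3-(methoxymethylidene)-1-methylcyclohexane-1-carboxylate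
Conditions: aq. CH2O, pyrrolidine (cat.), EtCO2H (cat.), iPrOH, 45 °C
Reagents that add atoms: formaldehyde, C=O
Why: Amine-catalysed Mannich condensation and elimination (α-methylenation) converts the only enolisable aldehyde into the 2-substituted acrolein and puts C17 in place. The buffered amine–acid medium should leave the enol ether intact.

Step 6
Reactants: 10 methyl (1S,2R)-2-(3-formylbut-3-en-1-yl)-3-(methoxymethylidene)-1-methylcyclohexane-1-carboxylate; 11 S-ethyl 2-(diethoxyphosphoryl)ethanethioate
Product: 12 methyl (1S,2R)-2-[(4E)-6-(ethylsulfanyl)-3-methylidene-6-oxohex-4-en-1-yl]-3-(methoxymethylidene)-1-methylcyclohexane-1-carboxylate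
Conditions: 11, LiCl, iPr2NEt, MeCN, 0 °C → rt
Reagents that add atoms: none
Why: Horner–Wadsworth–Emmons olefination under mild LiCl/amine conditions should give the E-configured unsaturated thioester; the enol ether and the methyl ester are inert to it.

Step 7
Reactants: 12 methyl (1S,2R)-2-[(4E)-6-(ethylsulfanyl)-3-methylidene-6-oxohex-4-en-1-yl]-3-(methoxymethylidene)-1-methylcyclohexane-1-carboxylate
Product: 13 methyl (1S,2R,3RS)-2-[(4E)-6-(ethylsulfanyl)-3-methylidene-6-oxohex-4-en-1-yl]-3-formyl-1-methylcyclohexane-1-carboxylate (both C10 epimers)
Conditions: 1 M HCl, THF, 0 °C → rt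
Reagents that add atoms: water, O
Why: Acid hydrolysis of the enol ether frees the C20 aldehyde as a mixture of C10 epimers, which does not matter because both give the same enolate. The electron-poor diene and the thioester should not be protonated under these conditions.

Step 8
Reactants: 13 methyl (1S,2R,3RS)-2-[(4E)-6-(ethylsulfanyl)-3-methylidene-6-oxohex-4-en-1-yl]-3-formyl-1-methylcyclohexane-1-carboxylate
Product: 16 methyl (1S,4aS,5S,8aR)-5-[2-(ethylsulfanyl)-2-oxoethyl]-4a-formyl-1-methyl-6-methylidenedecahydronaphthalene-1-carboxylate, via potassium aldehyde enolate 14 (not isolated), via potassium thioester enolate 15 (not isolated)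
Conditions: KN(SiMe3)2 (1.05 equiv), THF (0.01 M), −78 °C; AcOH, −78 °C
Reagents that add atoms: none
Why: KN(SiMe3)2 removes the single α-hydrogen of either C10 epimer to give the planar enolate 14, so the epimers converge. C10 then adds to C9, the β-carbon of the unsaturated thioester, in an intramolecular Michael addition (closest known type: 6-exo-trig closure of an α-branched aldehyde enolate onto an unsaturated ester or thioester), and enolate 15 is protonated at C11 on quenching. Ring B closes 6-exo-trig through a chair in which C8 is the sp2 ring atom. At C10 the axial C19 ester, 1,3 to C10, blocks the β-face, so C9 should bond from the α-face and C20 becomes axial and β (trans-decalin). At C9 the CH=CH–COSEt unit should sit equatorial in that chair, away from the axial H5 and H7, which gives the β side chain. The step needs 1,4- over 1,6-regioselectivity, because attack at C17 would also close a six-membered ring (6-endo): the 1,6-mode needs C17, C8, C9, C11 and C12 coplanar with C7 in that plane, which strains the forming ring, whereas the 1,4-mode only needs C9=C11–C12 planar and lets C8 twist into the chair. Low temperature, the potassium counter-ion and a cold quench should keep the reaction under kinetic control, since 15 is more basic than 14 and the addition should not reverse. The product aldehyde has no α-hydrogen and cannot epimerise.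

Step 9
Reactants: 16 methyl (1S,4aS,5S,8aR)-5-[2-(ethylsulfanyl)-2-oxoethyl]-4a-formyl-1-methyl-6-methylidenedecahydronaphthalene-1-carboxylate
Product: 17 methyl (1S,4aS,5S,8aR)-5-(2-hydroxyethyl)-4a-(hydroxymethyl)-1-methyl-6-methylidenedecahydronaphthalene-1-carboxylate
Conditions: LiBH4, THF, 0 °C → rt
Reagents that add atoms: none
Why: Borohydride reduces the aldehyde and the thioester to the diol, while the axial neopentyl methyl ester at C4 should be too hindered to react at this temperature. C20 is taken to the alcohol on purpose, because a C12 hydroxyl beside a C20 formyl group would close to a six-membered hemiacetal.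

Step 10
Reactants: 17 methyl (1S,4aS,5S,8aR)-5-(2-hydroxyethyl)-4a-(hydroxymethyl)-1-methyl-6-methylidenedecahydronaphthalene-1-carboxylate
Product: 18 methyl (1S,4aS,5S,8aR)-4a-(hydroxymethyl)-5-(2-iodoethyl)-1-methyl-6-methylidenedecahydronaphthalene-1-carboxylate
Conditions: I2, PPh3, imidazole, CH2Cl2, 0 °C
Reagents that add atoms: iodine, [I][I]
Why: Appel iodination: the unhindered C12 hydroxyl is activated by the phosphine–iodine reagent and displaced by iodide, whereas the C20 hydroxyl is neopentyl and cannot undergo backside displacement.

Step 11
Reactants: 18 methyl (1S,4aS,5S,8aR)-4a-(hydroxymethyl)-5-(2-iodoethyl)-1-methyl-6-methylidenedecahydronaphthalene-1-carboxylate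
Product: 19 methyl (1S,4aS,5S,8aR)-4a-formyl-5-(2-iodoethyl)-1-methyl-6-methylidenedecahydronaphthalene-1-carboxylate
Conditions: Dess–Martin periodinane, CH2Cl2, 0 °C → rt
Reagents that add atoms: none
Why: Dess–Martin oxidation returns C20 to the aldehyde under mild conditions that should leave the primary iodide and the exocyclic alkene untouched. The aldehyde has no α-hydrogen and cannot epimerise.

Step 12
Reactants: 19 methyl (1S,4aS,5S,8aR)-4a-formyl-5-(2-iodoethyl)-1-methyl-6-methylidenedecahydronaphthalene-1-carboxylate; 20 3-bromofuran-2(5H)-one
Product: 22 methyl (1S,4aS,5S,8aR)-4a-formyl-1-methyl-6-methylidene-5-[2-(2-oxo-2,5-dihydrofuran-3-yl)ethyl]decahydronaphthalene-1-carboxylate, via alkylzinc iodide 21 (not isolated)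
Conditions: Zn dust, I2 (cat.), DMA, rt; then 20, Pd2(dba)3 (cat.), SPhos (cat.), THF, rt
Reagents that add atoms: none
Why: Zinc inserts into the primary C–I bond, and 21 undergoes Negishi sp3–sp2 coupling at the C–Br bond of 20 on zerovalent palladium. Alkylzinc halides are poor nucleophiles toward the hindered quaternary aldehyde and toward the butenolide as a Michael acceptor, and the biarylphosphine favours reductive elimination over β-hydride elimination.

## Compound list

1 | methyl 3-oxocyclohex-1-ene-1-carboxylate | COC(=O)C1=CC(=O)CCC1 | starting material
2 | 3-bromoprop-1-ene (allyl bromide) | C=CCBr | starting material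
3 | methyl (1R)-3-{[diethoxy(methyl)silyl]oxy}cyclohex-2-ene-1-carboxylate | C1=C(O[Si](C)(OCC)OCC)CCC[C@H]1C(=O)OC | intermediate
4 | methyl (1R,2S)-3-oxo-2-(prop-2-en-1-yl)cyclohexane-1-carboxylate | C=CC[C@@H]1C(=O)CCC[C@H]1C(=O)OC | intermediate
5 | (methoxymethyl)triphenylphosphonium chloride | COC[P+](c1ccccc1)(c1ccccc1)c1ccccc1.[Cl-] | starting material
6 | methyl (1R,2S)-3-(methoxymethylidene)-2-(prop-2-en-1-yl)cyclohexane-1-carboxylate (E/Z mixture) | C=CC[C@@H]1C(=COC)CCC[C@H]1C(=O)OC | intermediate
7 | lithium enolate of ester 6 (C4=C19(OMe)O−, C5 as in 6) | C=CC[C@@H]1C(=COC)CCCC1=C([O-])OC.[Li+] | intermediate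
8 | methyl (1S,2R)-3-(methoxymethylidene)-1-methyl-2-(prop-2-en-1-yl)cyclohexane-1-carboxylate (E/Z mixture) | C=CC[C@@H]1C(=COC)CCC[C@]1(C)C(=O)OC | intermediate
9 | methyl (1S,2R)-3-(methoxymethylidene)-1-methyl-2-(4-oxobutyl)cyclohexane-1-carboxylate | O=CCCC[C@@H]1C(=COC)CCC[C@]1(C)C(=O)OC | intermediate
10 | methyl (1S,2R)-2-(3-formylbut-3-en-1-yl)-3-(methoxymethylidene)-1-methylcyclohexane-1-carboxylate | C=C(C=O)CC[C@@H]1C(=COC)CCC[C@]1(C)C(=O)OC | intermediate
11 | S-ethyl 2-(diethoxyphosphoryl)ethanethioate | CCOP(=O)(OCC)CC(=O)SCC | starting material
12 | methyl (1S,2R)-2-[(4E)-6-(ethylsulfanyl)-3-methylidene-6-oxohex-4-en-1-yl]-3-(methoxymethylidene)-1-methylcyclohexane-1-carboxylate | CCSC(=O)/C=C/C(=C)CC[C@@H]1C(=COC)CCC[C@]1(C)C(=O)OC | intermediate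
13 | methyl (1S,2R,3RS)-2-[(4E)-6-(ethylsulfanyl)-3-methylidene-6-oxohex-4-en-1-yl]-3-formyl-1-methylcyclohexane-1-carboxylate | CCSC(=O)/C=C/C(=C)CC[C@@H]1C(C=O)CCC[C@]1(C)C(=O)OC | intermediate
14 | potassium enolate of aldehyde 13 (O−–C20=C10, C4 and C5 as in 13) | CCSC(=O)/C=C/C(=C)CC[C@@H]1C(=C[O-])CCC[C@]1(C)C(=O)OC.[K+] | intermediate
15 | potassium thioester enolate of 16 (O−–C12=C11, stereocentres as in 16) | C=C1CC[C@@H]2[C@](C=O)(CCC[C@]2(C)C(=O)OC)[C@H]1C=C([O-])SCC.[K+] | intermediate
16 | methyl (1S,4aS,5S,8aR)-5-[2-(ethylsulfanyl)-2-oxoethyl]-4a-formyl-1-methyl-6-methylidenedecahydronaphthalene-1-carboxylate | C=C1CC[C@@H]2[C@](C=O)(CCC[C@]2(C)C(=O)OC)[C@H]1CC(=O)SCC | intermediate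
17 | methyl (1S,4aS,5S,8aR)-5-(2-hydroxyethyl)-4a-(hydroxymethyl)-1-methyl-6-methylidenedecahydronaphthalene-1-carboxylate | C=C1CC[C@@H]2[C@](CO)(CCC[C@]2(C)C(=O)OC)[C@H]1CCO | intermediate
18 | methyl (1S,4aS,5S,8aR)-4a-(hydroxymethyl)-5-(2-iodoethyl)-1-methyl-6-methylidenedecahydronaphthalene-1-carboxylate | C=C1CC[C@@H]2[C@](CO)(CCC[C@]2(C)C(=O)OC)[C@H]1CC[I] | intermediate
19 | methyl (1S,4aS,5S,8aR)-4a-formyl-5-(2-iodoethyl)-1-methyl-6-methylidenedecahydronaphthalene-1-carboxylate | C=C1CC[C@@H]2[C@](C=O)(CCC[C@]2(C)C(=O)OC)[C@H]1CC[I] | intermediate
20 | 3-bromofuran-2(5H)-one | O=C1OCC=C1Br | starting material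
21 | alkylzinc iodide from 19 (C12–Zn–I, stereocentres as in 19) | C=C1CC[C@@H]2[C@](C=O)(CCC[C@]2(C)C(=O)OC)[C@H]1CC[Zn][I] | intermediate
22 | methyl (1S,4aS,5S,8aR)-4a-formyl-1-methyl-6-methylidene-5-[2-(2-oxo-2,5-dihydrofuran-3-yl)ethyl]decahydronaphthalene-1-carboxylate | C=C1CC[C@@H]2[C@](C=O)(CCC[C@]2(C)C(=O)OC)[C@H]1CCC1=CCOC1=O | target

## Step count and least certain steps

Total step count: 12. Longest linear sequence: 12 steps (1 → 22).

**Step 8 (key step).** The most likely failure is ring closure at C17 instead of C9 (1,6-addition, 6-endo), because C17 is an unhindered terminus of the dienyl thioester and is also six atoms from C10. A second risk is attack on the β-face of the enolate, which would give the cis-decalin. The fallback masks C17 so that only the 1,4-mode exists; it sets out from 10 and comes back at 16. Conjugate addition of thiophenol (Et3N cat.) to the enal gives the β-sulfanyl aldehyde methyl (1S,2R)-2-[3-formyl-4-(phenylsulfanyl)butyl]-3-(methoxymethylidene)-1-methylcyclohexane-1-carboxylate F1. Olefination with 11 as in step 6 gives the unsaturated thioester F2, and acid hydrolysis as in step 7 gives the aldehyde F3, whose acceptor has no δ-position. KN(SiMe3)2 closes ring B to the sulfide-bearing decalin F4. NaIO4 oxidises the sulfide to the sulfoxide F5, and heating in toluene eliminates toward C8, the only β-hydrogen, which releases the methylene and gives 16.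

**Step 1.** The most likely failures are hydride transfer to the wrong end of the doubly activated alkene (which would give an ester enolate and an uncontrolled C4), low enantioselectivity, or proton exchange of the fluoride-generated enolate before allylation. The fallback sets out from 1 and comes back at 8. Conjugate addition of Me2Zn, catalysed by (CuOTf)2·C6H6 and a chiral sulfonate-bearing N-heterocyclic carbene (as its silver complex), is a reaction type established for cyclic β-ester enones and makes the quaternary C4 directly. Allylation in the same flask with allyl acetate and Pd(PPh3)4, then base equilibration at C5 and separation of epimers, gives methyl (1S,2S)-1-methyl-3-oxo-2-(prop-2-en-1-yl)cyclohexane-1-carboxylate F6. Wittig reaction with 5 as in step 2 gives 8 and makes step 3 unnecessary. The price is weaker control at C5, since a methyl group and an ester on C4 differ little in size.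

**Step 12.** The most likely failure is intramolecular addition of the alkylzinc to the C20 aldehyde (a five-membered ring), or protonation of the zinc reagent before coupling. The fallback keeps C20 as a protected alcohol through the coupling; it sets out from 18 and comes back at 22. Silylation with Et3SiOTf and 2,6-lutidine gives the triethylsilyl ether F7. Zinc insertion as in step 12 gives the alkylzinc iodide F8, and coupling with 20 gives the butenolide silyl ether F9. HF·pyridine removes the silyl group to give the alcohol F10, and Dess–Martin oxidation gives 22.

**Step 10.** The most likely failure is cyclisation of the activated C12 oxygen onto the nearby C20 hydroxyl to give a tetrahydropyran, in place of displacement by iodide. The fallback uses a less reactive leaving group in two stages; it sets out from 17 and comes back at 18. TsCl in pyridine at 0 °C sulfonylates only the unhindered hydroxyl and gives the mono-tosylate F11, and NaI in acetone then gives 18.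

Further compounds
F1 | step 8 | methyl (1S,2R)-2-[3-formyl-4-(phenylsulfanyl)butyl]-3-(methoxymethylidene)-1-methylcyclohexane-1-carboxylate (C8 epimers) | O=CC(CSc1ccccc1)CC[C@@H]1C(=COC)CCC[C@]1(C)C(=O)OC
F2 | step 8 | methyl (1S,2R)-2-{(4E)-6-(ethylsulfanyl)-6-oxo-3-[(phenylsulfanyl)methyl]hex-4-en-1-yl}-3-(methoxymethylidene)-1-methylcyclohexane-1-carboxylate | CCSC(=O)/C=C/C(CSc1ccccc1)CC[C@@H]1C(=COC)CCC[C@]1(C)C(=O)OC
F3 | step 8 | methyl (1S,2R,3RS)-2-{(4E)-6-(ethylsulfanyl)-6-oxo-3-[(phenylsulfanyl)methyl]hex-4-en-1-yl}-3-formyl-1-methylcyclohexane-1-carboxylate | CCSC(=O)/C=C/C(CSc1ccccc1)CC[C@@H]1C(C=O)CCC[C@]1(C)C(=O)OC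
F4 | step 8 | methyl (1S,4aS,5S,8aR)-5-[2-(ethylsulfanyl)-2-oxoethyl]-4a-formyl-1-methyl-6-[(phenylsulfanyl)methyl]decahydronaphthalene-1-carboxylate (C8 epimers) | c1ccccc1SCC1CC[C@@H]2[C@](C=O)(CCC[C@]2(C)C(=O)OC)[C@H]1CC(=O)SCC
F5 | step 8 | methyl (1S,4aS,5S,8aR)-6-[(benzenesulfinyl)methyl]-5-[2-(ethylsulfanyl)-2-oxoethyl]-4a-formyl-1-methyldecahydronaphthalene-1-carboxylate | O=S(c1ccccc1)CC1CC[C@@H]2[C@](C=O)(CCC[C@]2(C)C(=O)OC)[C@H]1CC(=O)SCC
F6 | step 1 | methyl (1S,2S)-1-methyl-3-oxo-2-(prop-2-en-1-yl)cyclohexane-1-carboxylate | C=CC[C@@H]1C(=O)CCC[C@]1(C)C(=O)OC
F7 | step 12 | methyl (1S,4aS,5S,8aR)-5-(2-iodoethyl)-1-methyl-6-methylidene-4a-{[(triethylsilyl)oxy]methyl}decahydronaphthalene-1-carboxylate | C=C1CC[C@@H]2[C@](CO[Si](CC)(CC)CC)(CCC[C@]2(C)C(=O)OC)[C@H]1CC[I]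
F8 | step 12 | alkylzinc iodide from F7 (C12–Zn–I) | C=C1CC[C@@H]2[C@](CO[Si](CC)(CC)CC)(CCC[C@]2(C)C(=O)OC)[C@H]1CC[Zn][I]
F9 | step 12 | methyl (1S,4aS,5S,8aR)-1-methyl-6-methylidene-5-[2-(2-oxo-2,5-dihydrofuran-3-yl)ethyl]-4a-{[(triethylsilyl)oxy]methyl}decahydronaphthalene-1-carboxylate | C=C1CC[C@@H]2[C@](CO[Si](CC)(CC)CC)(CCC[C@]2(C)C(=O)OC)[C@H]1CCC1=CCOC1=O
F10 | step 12 | methyl (1S,4aS,5S,8aR)-4a-(hydroxymethyl)-1-methyl-6-methylidene-5-[2-(2-oxo-2,5-dihydrofuran-3-yl)ethyl]decahydronaphthalene-1-carboxylate | C=C1CC[C@@H]2[C@](CO)(CCC[C@]2(C)C(=O)OC)[C@H]1CCC1=CCOC1=O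
F11 | step 10 | methyl (1S,4aS,5S,8aR)-4a-(hydroxymethyl)-1-methyl-6-methylidene-5-{2-[(4-methylbenzenesulfonyl)oxy]ethyl}decahydronaphthalene-1-carboxylate | C=C1CC[C@@H]2[C@](CO)(CCC[C@]2(C)C(=O)OC)[C@H]1CCOS(=O)(=O)c1ccc(C)cc1
A1 | alternative 1 | ring B ketone: methyl 2-[3-{2-[(tert-butyldimethylsilyl)oxy]ethyl}-2-ethenyl-2-[(methoxymethoxy)methyl]-4-oxocyclohexyl]acetate, configured as in the SMILES | O=C1CC[C@@H](CC(=O)OC)[C@](COCOC)(C=C)[C@H]1CCO[Si](C)(C)C(C)(C)C
A2 | alternative 2 | 8-phenylmenthyl 5-{2-[(tert-butyldiphenylsilyl)oxy]ethyl}-4a-[(methoxymethoxy)methyl]-1-methyl-6-methylidene-2-oxodecahydronaphthalene-1-carboxylate, configured as in the SMILES | C=C1CC[C@@H]2[C@](COCOC)(CCC(=O)[C@]2(C)C(=O)O[C@@H]3C[C@H](C)CC[C@H]3C(C)(C)c3ccccc3)[C@H]1CCO[Si](c1ccccc1)(c1ccccc1)C(C)(C)C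
A3 | alternative 3 | cyclobutane-fused 19,20-lactone keto ester (C10–C20 and C9–C11 bonds formed, C8 ketone, methyl ester on C11), configured as in the SMILES | O=C1CC[C@@H]2[C@@]34CCC[C@]2(C)C(=O)O[C@H]3[C@H](C(=O)OC)[C@@H]14
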